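**Strategy.** Ring A of the target (carbocycle C4a–C5–C6–C7–C8–C8a, chromene numbering) is a 1,3,5-trioxygenated six-membered ring whose C4a–C8a edge belongs to dihydropyranone ring B. It is disconnected across C5–C6 and C7–C8. C6–C7 comes from an aldoketene carrying the C11 side chain. C5, C4a, C8a and C8 pre-exist as the ester carbon, C5, C6 and 6-CH2 of a 5-ethoxycarbonyl-2,3-dihydro-4-pyranone that already holds three stereocentres. In one flask, photo-Wolff rearrangement, γ-C-acylation of the pyranone dienolate and Claisen closure with aromatisation build ring A. A final ligand-controlled dearomative prenylation creates quaternary C6.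

Key step: step 13

Remark (numbering): target positions are O1, C2 (Me), C3 (Me), C4 (enol C–OH), C4a, C5 (C=O), C6 (quaternary), C7 (C=O), C8, C8a.
Remark (assumption): the facial sense of the catalyst-controlled steps 2 and 5 is taken from the accepted models for these catalyst families; if a step delivers the antipodal centre, the mirror-image or pseudo-enantiomeric ligand ((R)-BINAP, (DHQD)2AQN) is used instead. The enantiomer of the bisphosphine that gives the 6S centre is used in step 14.
Remark (tautomers): 22, 26 and 29 are tautomeric mixtures and are drawn in one form; 29 is drawn as the given enol.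

**Step 1**
Reactants: 1 4-methylpent-4-en-1-ol; 2 ethyl (triphenyl-λ5-phosphanylidene)acetate
Product: 4 ethyl (2E)-6-methylhepta-2,6-dienoate, via aldehyde 3 (not isolated)
Conditions: IBX (1.3 equiv), 2 (1.3 equiv), DMSO, rt
Reagents that add atoms: none
Why: IBX oxidises the primary alcohol to the volatile aldehyde 3, which is trapped in situ by the stabilised ylide in a Wittig reaction that should give the (E)-enoate (tandem oxidation–Wittig olefination).

**Step 2**
Reactants: 4 ethyl (2E)-6-methylhepta-2,6-dienoate; 5 (2-methylprop-1-en-1-yl)boronic acid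
Product: 6 ethyl (3R)-6-methyl-3-(2-methylprop-1-en-1-yl)hept-6-enoate
Conditions: [Rh(OH)((S)-binap)]2 (1.5 mol%), 5 (2.5 equiv), dioxane/H2O (10:1), 40 °C
Reagents that add atoms: none
Why: Rhodium-catalysed asymmetric 1,4-addition of an alkenylboronic acid to an (E)-enoate (Hayashi–Miyaura reaction): the alkenylrhodium–(S)-BINAP species should insert the enoate on the face that the accepted model predicts to give the 3R centre, and the remote 1,1-disubstituted alkene is not an acceptor.

**Step 3**
Reactants: 6 ethyl (3R)-6-methyl-3-(2-methylprop-1-en-1-yl)hept-6-enoate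
Product: 7 (3R)-6-methyl-3-(2-methylprop-1-en-1-yl)hept-6-enoic acid
Conditions: LiOH, THF/MeOH/H2O, rt; then 1 M HCl
Reagents that add atoms: lithium hydroxide [Li+].[OH-]
Why: Ester saponification; the stereocentre is β to the carbonyl and cannot epimerise.

**Step 4**
Reactants: 7 (3R)-6-methyl-3-(2-methylprop-1-en-1-yl)hept-6-enoic acid; 8 (trimethylsilyl)diazomethane
Product: 10 (4R)-1-diazo-7-methyl-4-(2-methylprop-1-en-1-yl)oct-7-en-2-one, via acid chloride 9 (not isolated)
Conditions: 1-chloro-N,N,2-trimethylprop-1-en-1-amine, CH2Cl2, 0 °C; then 8 (2 equiv), MeCN/THF, 0 °C → rt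
Reagents that add atoms: none
Why: The α-chloroenamine forms the acid chloride under neutral conditions (no HCl to add to the alkenes) and C-acylation of (trimethylsilyl)diazomethane followed by protodesilylation gives the α-diazoketone, the first half of an Arndt–Eistert homologation.

**Step 5**
Reactants: 11 3-phenylglutaric anhydride (4-phenyloxane-2,6-dione)
Product: 12 (3R)-5-(benzyloxy)-5-oxo-3-phenylpentanoic acid
Conditions: BnOH (1.5 equiv), (DHQ)2AQN (10 mol%), Et2O, −30 °C
Reagents that add atoms: benzyl alcohol OCc1ccccc1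
Why: Cinchona-alkaloid-catalysed enantiotopic-group-selective alcoholysis (desymmetrisation) of the prochiral cyclic anhydride, in which general-base activation of benzyl alcohol in the chiral pocket should select one carbonyl and set the benzylic centre as R.

**Step 6**
Reactants: 12 (3R)-5-(benzyloxy)-5-oxo-3-phenylpentanoic acid; 13 potassium ethyl malonate
Product: 15 1-benzyl 7-ethyl (3R)-5-oxo-3-phenylheptanedioate, via acyl imidazole 14 (not isolated)
Conditions: CDI, THF, rt; then 13, MgCl2, Et3N, MeCN, rt → 45 °C; then 1 M HCl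
Reagents that add atoms: none
Why: Masamune–Brooks homologation: the acyl imidazole acylates the magnesium enolate of the malonate half-ester and decarboxylation gives the β-keto ester without touching the benzylic centre.

**Step 7**
Reactants: 16 (4S)-4-benzyl-3-propanoyl-1,3-oxazolidin-2-one; 17 acetaldehyde
Product: 18 (4S)-4-benzyl-3-[(2S,3R)-3-hydroxy-2-methylbutanoyl]-1,3-oxazolidin-2-one
Conditions: Bu2BOTf, iPr2NEt, CH2Cl2, 0 °C; 17, −78 → 0 °C; then pH 7 buffer, H2O2, MeOH
Reagents that add atoms: none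
Why: Evans syn-aldol reaction: the (Z)-boron enolate reacts through a chair Zimmerman–Traxler transition state on the face opposite the benzyl group of the auxiliary, setting 2S,3R (the future cis-2,3-dimethyl pair of ring B).

**Step 8**
Reactants: 18 (4S)-4-benzyl-3-[(2S,3R)-3-hydroxy-2-methylbutanoyl]-1,3-oxazolidin-2-one
Product: 19 (4S)-4-benzyl-3-[(2S,3R)-2-methyl-3-(triethylsilyloxy)butanoyl]-1,3-oxazolidin-2-one
Conditions: TESCl, imidazole, DMF, 0 °C → rt
Reagents that add atoms: chlorotriethylsilane CC[Si](Cl)(CC)CC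
Why: Silylation of the secondary alcohol so that the acid can later be activated as its chloride.

**Step 9**
Reactants: 19 (4S)-4-benzyl-3-[(2S,3R)-2-methyl-3-(triethylsilyloxy)butanoyl]-1,3-oxazolidin-2-one
Product: 20 (2S,3R)-2-methyl-3-(triethylsilyloxy)butanoic acid
Conditions: LiOH, H2O2, THF/H2O, 0 °C; then Na2SO3; then 1 M HCl
Reagents that add atoms: hydrogen peroxide OO
Why: Hydroperoxide cleavage of the imide at the exocyclic carbonyl releases the acid without epimerisation at C2 and returns the auxiliary.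

**Step 10**
Reactants: 20 (2S,3R)-2-methyl-3-(triethylsilyloxy)butanoic acid; 15 1-benzyl 7-ethyl (3R)-5-oxo-3-phenylheptanedioate
Product: 22 1-benzyl 7-ethyl (3R)-6-[(2S,3R)-2-methyl-3-(triethylsilyloxy)butanoyl]-5-oxo-3-phenylheptanedioate (keto–enol mixture), via acid chloride 21 (not isolated)
Conditions: 20, 1-chloro-N,N,2-trimethylprop-1-en-1-amine, CH2Cl2, 0 °C; then added to 15, MgCl2, pyridine, CH2Cl2, 0 °C → rt
Reagents that add atoms: none
Why: Magnesium-chelate-directed C-acylation of a β-keto ester by an acid chloride (soft enolisation with MgCl2/pyridine), which should favour C- over O-acylation and leave the α-stereocentre of the acid chloride intact because no strong base is present.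

**Step 11**
Reactants: 22 1-benzyl 7-ethyl (3R)-6-[(2S,3R)-2-methyl-3-(triethylsilyloxy)butanoyl]-5-oxo-3-phenylheptanedioate
Product: 23 ethyl (2R,3S)-6-[(2R)-4-(benzyloxy)-4-oxo-2-phenylbutyl]-2,3-dimethyl-4-oxo-3,4-dihydro-2H-pyran-5-carboxylate
Conditions: TFA/CH2Cl2 (1:5), H2O (2 equiv), 0 °C → rt
Reagents that add atoms: none
Why: Acid removes the silyl ether and the freed hydroxyl adds to the C5 ketone (six-membered hemiketal) and dehydrates to the vinylogous ester (cyclodehydration to a 2,3-dihydro-4-pyranone), fixing the ring oxygen on the carbon that bears the phenylbutanoate chain while the cis-methyl pair is retained because its α-carbon lies next to an enolised tricarbonyl.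

**Step 12**
Reactants: 23 ethyl (2R,3S)-6-[(2R)-4-(benzyloxy)-4-oxo-2-phenylbutyl]-2,3-dimethyl-4-oxo-3,4-dihydro-2H-pyran-5-carboxylate
Product: 24 (3R)-4-[(2R,3S)-5-(ethoxycarbonyl)-2,3-dimethyl-4-oxo-3,4-dihydro-2H-pyran-6-yl]-3-phenylbutanoic acid
Conditions: H2 (1 atm), 10% Pd/C, EtOAc, rt
Reagents that add atoms: none
Why: Hydrogenolysis of the benzyl ester frees the acid, so that the key step meets a carboxylate instead of an enolisable ester, and the tetrasubstituted push–pull alkene should resist hydrogenation.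

**Step 13**
Reactants: 10 (4R)-1-diazo-7-methyl-4-(2-methylprop-1-en-1-yl)oct-7-en-2-one; 24 (3R)-4-[(2R,3S)-5-(ethoxycarbonyl)-2,3-dimethyl-4-oxo-3,4-dihydro-2H-pyran-6-yl]-3-phenylbutanoic acid
Product: 27 (3R)-3-[(2R,3S)-5,7-dihydroxy-2,3-dimethyl-6-[(2R)-5-methyl-2-(2-methylprop-1-en-1-yl)hex-5-en-1-yl]-4-oxo-3,4-dihydro-2H-chromen-8-yl]-3-phenylpropanoic acid, via ketene 25 (not isolated), via triketo ester 26 (not isolated)
Conditions: 10, hν (365 nm), THF, −78 °C; transferred to 24 + LiN(SiMe3)2 (2.1 equiv), THF, −78 °C; then LiN(iPr)2 (2.2 equiv), −78 → 0 °C; then 1 M HCl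
Reagents that add atoms: none
Why: Irradiation of 10 expels N2 and the C3 methylene migrates to the diazo carbon (Wolff rearrangement), giving aldoketene 25 whose terminal carbon is the future C6 and whose carbonyl carbon is the future C7. The dilithium salt of 24 (carboxylate plus extended dienolate) attacks the ketene carbonyl carbon through its γ-carbon (the 6-CH2), forming C7–C8; after LiN(iPr)2 regenerates the carbanion at C6, this carbon adds to the ring B ester carbon with loss of ethoxide, forming C5–C6, and two enolisations aromatise ring A to the phloroglucinol-type chromanone 27. The closest known reaction types are the Staunton–Weinreb-type anionic [4+2] annulation, ketene C-acylation of enolates and the biomimetic Claisen cyclisation of 3,5-diketo esters to acylphloroglucinols. Ring A closes in a 6-(enolendo)-exo-trig Claisen (Dieckmann-type) mode. No stereocentre is created (C6 and C8 become sp2), and the existing centres at C2 and C3 should not enolise while the C4 carbonyl is part of the delocalised anion. The step needs γ-C- over O- or α-acylation and Claisen over aldol closure: O- and α-adducts of a ketene can revert while the γ-adduct cannot, an aldol adduct at C4 would be a bridged alkoxide that cannot aromatise and reverts, and the free carboxylate (instead of an ester) removes a competing Dieckmann nucleophile.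

**Step 14**
Reactants: 27 (3R)-3-[(2R,3S)-5,7-dihydroxy-2,3-dimethyl-6-[(2R)-5-methyl-2-(2-methylprop-1-en-1-yl)hex-5-en-1-yl]-4-oxo-3,4-dihydro-2H-chromen-8-yl]-3-phenylpropanoic acid; 28 3-methylbut-2-en-1-yl acetate
Product: 29 (3R)-3-[(2R,3S,6S)-4-hydroxy-2,3-dimethyl-6-(3-methylbut-2-en-1-yl)-6-[(2R)-5-methyl-2-(2-methylprop-1-en-1-yl)hex-5-en-1-yl]-5,7-dioxo-2,3,6,7-tetrahydro-5H-chromen-8-yl]-3-phenylpropanoic acid (CNP0155375.4)
Conditions: Pd2(dba)3·CHCl3 (2.5 mol%), trans-N,N'-(cyclohexane-1,2-diyl)bis[2-(diphenylphosphanyl)benzamide] (7.5 mol%, with the enantiomer chosen for (6S)-29), 28 (1.1 equiv), Et3N (3 equiv), CH2Cl2, 0 °C → rt; then aq. citric acid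
Reagents that add atoms: none
Why: Palladium-catalysed asymmetric allylic alkylation (Tsuji–Trost dearomatisation of an acylphloroglucinol): the π-prenylpalladium cation held in the chiral pocket of the bisphosphine is attacked at its unsubstituted terminus by C6 of the phenoxide, the only ring carbon flanked by two oxygens, on the face selected by the ligand, which should set C6 as S, while O-prenylated material re-ionises and funnels to the C-alkylated triketone.

**Compound list**
1 | 4-methylpent-4-en-1-ol | C=C(C)CCCO | starting material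
2 | ethyl (triphenyl-λ5-phosphanylidene)acetate | CCOC(=O)C=P(c1ccccc1)(c1ccccc1)c1ccccc1 | starting material
3 | 4-methylpent-4-enal | C=C(C)CCC=O | intermediate
4 | ethyl (2E)-6-methylhepta-2,6-dienoate | C=C(C)CC/C=C/C(=O)OCC | intermediate
5 | (2-methylprop-1-en-1-yl)boronic acid | CC(C)=CB(O)O | starting material
6 | ethyl (3R)-6-methyl-3-(2-methylprop-1-en-1-yl)hept-6-enoate | C=C(C)CC[C@@H](C=C(C)C)CC(=O)OCC | intermediate
7 | (3R)-6-methyl-3-(2-methylprop-1-en-1-yl)hept-6-enoic acid | C=C(C)CC[C@@H](C=C(C)C)CC(=O)O | intermediate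
8 | (trimethylsilyl)diazomethane | C[Si](C)(C)C=[N+]=[N-] | starting material
9 | (3R)-6-methyl-3-(2-methylprop-1-en-1-yl)hept-6-enoyl chloride | C=C(C)CC[C@@H](C=C(C)C)CC(=O)Cl | intermediate
10 | (4R)-1-diazo-7-methyl-4-(2-methylprop-1-en-1-yl)oct-7-en-2-one | C=C(C)CC[C@@H](C=C(C)C)CC(=O)C=[N+]=[N-] | intermediate
11 | 3-phenylglutaric anhydride (4-phenyloxane-2,6-dione) | O=C1CC(c2ccccc2)CC(=O)O1 | starting material
12 | (3R)-5-(benzyloxy)-5-oxo-3-phenylpentanoic acid | OC(=O)C[C@H](CC(=O)OCc1ccccc1)c1ccccc1 | intermediate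
13 | potassium ethyl malonate (potassium 3-ethoxy-3-oxopropanoate) | CCOC(=O)CC(=O)[O-].[K+] | starting material
14 | benzyl (3R)-5-(1H-imidazol-1-yl)-5-oxo-3-phenylpentanoate | O=C(C[C@H](CC(=O)OCc1ccccc1)c1ccccc1)n1ccnc1 | intermediate
15 | 1-benzyl 7-ethyl (3R)-5-oxo-3-phenylheptanedioate | CCOC(=O)CC(=O)C[C@H](CC(=O)OCc1ccccc1)c1ccccc1 | intermediate
16 | (4S)-4-benzyl-3-propanoyl-1,3-oxazolidin-2-one | O=C1OC[C@H](Cc2ccccc2)N1C(=O)CC | starting material
17 | acetaldehyde | CC=O | starting material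
18 | (4S)-4-benzyl-3-[(2S,3R)-3-hydroxy-2-methylbutanoyl]-1,3-oxazolidin-2-one | O=C1OC[C@H](Cc2ccccc2)N1C(=O)[C@@H](C)[C@@H](C)O | intermediate
19 | (4S)-4-benzyl-3-[(2S,3R)-2-methyl-3-(triethylsilyloxy)butanoyl]-1,3-oxazolidin-2-one | O=C1OC[C@H](Cc2ccccc2)N1C(=O)[C@@H](C)[C@@H](C)O[Si](CC)(CC)CC | intermediate
20 | (2S,3R)-2-methyl-3-(triethylsilyloxy)butanoic acid | OC(=O)[C@@H](C)[C@@H](C)O[Si](CC)(CC)CC | intermediate
21 | (2S,3R)-2-methyl-3-(triethylsilyloxy)butanoyl chloride | ClC(=O)[C@@H](C)[C@@H](C)O[Si](CC)(CC)CC | intermediate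
22 | 1-benzyl 7-ethyl (3R)-6-[(2S,3R)-2-methyl-3-(triethylsilyloxy)butanoyl]-5-oxo-3-phenylheptanedioate (keto–enol mixture, C6 not assigned) | CCOC(=O)C(C(=O)C[C@H](CC(=O)OCc1ccccc1)c1ccccc1)C(=O)[C@@H](C)[C@@H](C)O[Si](CC)(CC)CC | intermediate
23 | ethyl (2R,3S)-6-[(2R)-4-(benzyloxy)-4-oxo-2-phenylbutyl]-2,3-dimethyl-4-oxo-3,4-dihydro-2H-pyran-5-carboxylate | O=C1[C@@H](C)[C@@H](C)OC(C[C@H](CC(=O)OCc2ccccc2)c2ccccc2)=C1C(=O)OCC | intermediate
24 | (3R)-4-[(2R,3S)-5-(ethoxycarbonyl)-2,3-dimethyl-4-oxo-3,4-dihydro-2H-pyran-6-yl]-3-phenylbutanoic acid | O=C1[C@@H](C)[C@@H](C)OC(C[C@H](CC(=O)O)c2ccccc2)=C1C(=O)OCC | intermediate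
25 | (4R)-7-methyl-4-(2-methylprop-1-en-1-yl)octa-1,7-dien-1-one (aldoketene) | C=C(C)CC[C@@H](C=C(C)C)CC=C=O | intermediate
26 | (3S,8R)-4-[(2R,3S)-5-(ethoxycarbonyl)-2,3-dimethyl-4-oxo-3,4-dihydro-2H-pyran-6-yl]-11-methyl-8-(2-methylprop-1-en-1-yl)-5-oxo-3-phenyldodec-11-enoic acid (C4 not assigned, enolisable; the C3 descriptor differs from 24 by priority only) | C=C(C)CC[C@@H](C=C(C)C)CCC(=O)C([C@H](CC(=O)O)c1ccccc1)C1=C(C(=O)OCC)C(=O)[C@@H](C)[C@@H](C)O1 | intermediate
27 | (3R)-3-[(2R,3S)-5,7-dihydroxy-2,3-dimethyl-6-[(2R)-5-methyl-2-(2-methylprop-1-en-1-yl)hex-5-en-1-yl]-4-oxo-3,4-dihydro-2H-chromen-8-yl]-3-phenylpropanoic acid | C=C(C)CC[C@@H](C=C(C)C)Cc1c(O)c2C(=O)[C@@H](C)[C@@H](C)Oc2c([C@H](CC(=O)O)c2ccccc2)c1O | intermediate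
28 | 3-methylbut-2-en-1-yl acetate (prenyl acetate) | CC(C)=CCOC(C)=O | starting material
29 | (3R)-3-[(2R,3S,6S)-4-hydroxy-2,3-dimethyl-6-(3-methylbut-2-en-1-yl)-6-[(2R)-5-methyl-2-(2-methylprop-1-en-1-yl)hex-5-en-1-yl]-5,7-dioxo-2,3,6,7-tetrahydro-5H-chromen-8-yl]-3-phenylpropanoic acid | C=C(C)CC[C@@H](C=C(C)C)C[C@@]1(CC=C(C)C)C(=O)C2=C(O)[C@@H](C)[C@@H](C)OC2=C([C@H](CC(=O)O)c2ccccc2)C1=O | target

**Totals.** Total step count: 14. Longest linear sequence: 8 steps (steps 7, 8, 9, 10, 11, 12, 13, 14).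

**Steps most likely to fail**

Step 13. After C-acylation the ketone enolate may be quenched by proton transfer, it may close through oxygen onto the ester (pyrone formation) instead of through carbon, or the aldoketene may dimerise before capture. The fallback sets out from 10 and 24 and comes back at 27; it separates the two bond formations and replaces the ketene by an isolable acyl donor. Silver-benzoate-catalysed Wolff rearrangement of 10 in aqueous dioxane (PhCO2Ag, Et3N) gives the homologous acid (4R)-7-methyl-4-(2-methylprop-1-en-1-yl)oct-7-enoic acid F1. CDI in THF converts it into 1-[(4R)-7-methyl-4-(2-methylprop-1-en-1-yl)oct-7-enoyl]-1H-imidazole F2. F2 acylates the dilithium salt of 24 (LiN(SiMe3)2, THF, −78 °C) at the 6-CH2 carbon, and triketo ester 26 is isolated. Claisen cyclisation and aromatisation under thermodynamic conditions (Mg(OMe)2, MeOH, reflux) should then give 27.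

Step 14. The ligand may discriminate poorly between the faces of a nucleophile that is remote from every stereocentre, reversible allyl transfer may erode the selectivity, and the carboxylate or a phenoxide may be O-prenylated. The fallback sets out from 27 and comes back at 29; it replaces palladium–ligand control by irreversible ion-pair-controlled alkylation of a neutral ester. Selective esterification of the carboxylate (MeI, KHCO3, DMF) gives methyl (3R)-3-[(2R,3S)-5,7-dihydroxy-2,3-dimethyl-6-[(2R)-5-methyl-2-(2-methylprop-1-en-1-yl)hex-5-en-1-yl]-4-oxo-3,4-dihydro-2H-chromen-8-yl]-3-phenylpropanoate F3. Solid–liquid phase-transfer C-alkylation (prenyl bromide, N-benzylcinchonidinium chloride, Cs2CO3, toluene/CHCl3, −20 °C) should give methyl (3R)-3-[(2R,3S,6S)-4-hydroxy-2,3-dimethyl-6-(3-methylbut-2-en-1-yl)-6-[(2R)-5-methyl-2-(2-methylprop-1-en-1-yl)hex-5-en-1-yl]-5,7-dioxo-2,3,6,7-tetrahydro-5H-chromen-8-yl]-3-phenylpropanoate F4. If the ion-pair control is incomplete, the C6 epimers of this neutral ester can be separated by chromatography. Hydrolysis (LiOH, THF/H2O, 0 °C → rt, then acid) gives 29.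

Step 11. The liberated hydroxyl may close onto the ethyl ester (lactonisation) instead of the C5 ketone, and acid may epimerise the carbon α to the ketone. The fallback sets out from 15 and 21 and comes back at 23; it closes ring B before the ester is present. Krapcho dealkoxycarbonylation of 15 (NaCl, wet DMSO, 140 °C) gives benzyl (3R)-5-oxo-3-phenylhexanoate F5. Its kinetic lithium enolate at the methyl group (LiN(SiMe3)2, two equivalents, THF, −78 °C) is C-acylated by 21 to benzyl (3R,8S,9R)-8-methyl-5,7-dioxo-3-phenyl-9-(triethylsilyloxy)decanoate F6. TFA/CH2Cl2/H2O removes the silyl group and closes the only available six-membered ring to benzyl (3R)-4-[(2R,3S)-2,3-dimethyl-4-oxo-3,4-dihydro-2H-pyran-6-yl]-3-phenylbutanoate F7. Iodination at C5 (I2, pyridine, CH2Cl2) gives benzyl (3R)-4-[(2R,3S)-5-iodo-2,3-dimethyl-4-oxo-3,4-dihydro-2H-pyran-6-yl]-3-phenylbutanoate F8. Palladium-catalysed ethoxycarbonylation (Pd(OAc)2, PPh3, CO, EtOH, Et3N, DMF, 60 °C) returns to 23.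

**Further compounds**
F1 | step 13 | (4R)-7-methyl-4-(2-methylprop-1-en-1-yl)oct-7-enoic acid | C=C(C)CC[C@@H](C=C(C)C)CCC(=O)O
F2 | step 13 | 1-[(4R)-7-methyl-4-(2-methylprop-1-en-1-yl)oct-7-enoyl]-1H-imidazole | C=C(C)CC[C@@H](C=C(C)C)CCC(=O)n1ccnc1
F3 | step 14 | methyl (3R)-3-[(2R,3S)-5,7-dihydroxy-2,3-dimethyl-6-[(2R)-5-methyl-2-(2-methylprop-1-en-1-yl)hex-5-en-1-yl]-4-oxo-3,4-dihydro-2H-chromen-8-yl]-3-phenylpropanoate | C=C(C)CC[C@@H](C=C(C)C)Cc1c(O)c2C(=O)[C@@H](C)[C@@H](C)Oc2c([C@H](CC(=O)OC)c2ccccc2)c1O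
F4 | step 14 | methyl (3R)-3-[(2R,3S,6S)-4-hydroxy-2,3-dimethyl-6-(3-methylbut-2-en-1-yl)-6-[(2R)-5-methyl-2-(2-methylprop-1-en-1-yl)hex-5-en-1-yl]-5,7-dioxo-2,3,6,7-tetrahydro-5H-chromen-8-yl]-3-phenylpropanoate | C=C(C)CC[C@@H](C=C(C)C)C[C@@]1(CC=C(C)C)C(=O)C2=C(O)[C@@H](C)[C@@H](C)OC2=C([C@H](CC(=O)OC)c2ccccc2)C1=O
F5 | step 11 | benzyl (3R)-5-oxo-3-phenylhexanoate | CC(=O)C[C@H](CC(=O)OCc1ccccc1)c1ccccc1
F6 | step 11 | benzyl (3R,8S,9R)-8-methyl-5,7-dioxo-3-phenyl-9-(triethylsilyloxy)decanoate | O=C(CC(=O)C[C@H](CC(=O)OCc1ccccc1)c1ccccc1)[C@@H](C)[C@@H](C)O[Si](CC)(CC)CC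
F7 | step 11 | benzyl (3R)-4-[(2R,3S)-2,3-dimethyl-4-oxo-3,4-dihydro-2H-pyran-6-yl]-3-phenylbutanoate | O=C1[C@@H](C)[C@@H](C)OC(C[C@H](CC(=O)OCc2ccccc2)c2ccccc2)=C1
F8 | step 11 | benzyl (3R)-4-[(2R,3S)-5-iodo-2,3-dimethyl-4-oxo-3,4-dihydro-2H-pyran-6-yl]-3-phenylbutanoate | O=C1[C@@H](C)[C@@H](C)OC(C[C@H](CC(=O)OCc2ccccc2)c2ccccc2)=C1I
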